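Everything rests on cutting ring B at C1–C8a and C4–C4a. Ring A (C5–C8 plus the fusion atoms), oxygenated at C6 and C7, has a mirror plane and is tied to ring B through C4a and C8a alone, so the aryne derived from it gives one product whichever way it adds. C1 with the anisyl group, C2 and C3 with their nitrogens and bare C4 come as one diene. Aryne Diels–Alder addition and SO2 loss build aromatic ring B, fully substituted, in one operation. The diene is an anisyl-bearing thieno[3,4-d]imidazol-2-one S,S-dioxide with both urea nitrogens Boc-protected; its partner is a bis(benzyloxy) ortho-silylaryl triflate.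

Key step: step 9

Remark: the target has no stereocentre. Labels C1–C8a refer to the naphthalene core (C1 anisyl, C2 and C3 formamido, C6 and C7 hydroxy), and formamide rotamers are not distinguished.
Design note: the anisyl group is attached by monobromination and cross-coupling rather than by direct C–H arylation. The thiophene has two equivalent α-C–H bonds and base-labile Boc groups, so the hot carbonate conditions of a direct arylation invite double arylation and Boc loss.

Step 1
Reactants: 1 3,4-diaminothiophene dihydrochloride
Product: 2 1,3-dihydro-2H-thieno[3,4-d]imidazol-2-one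
Conditions: CDI (1.2 equiv), Et3N (2.2 equiv), DMF, 0 °C → rt, N2; precipitation with water
Reagents that add atoms: 1,1'-carbonyldiimidazole, O=C(n1ccnc1)n1ccnc1
Why: Carbonylative cyclisation by double N-acylation, in which the air-sensitive diamine is set free only in situ and the second acyl transfer is a fast five-membered ring closure to a stable, poorly soluble cyclic urea.

Step 2
Reactants: 2 1,3-dihydro-2H-thieno[3,4-d]imidazol-2-one
Product: 3 di-tert-butyl 2-oxo-thieno[3,4-d]imidazole-1,3-dicarboxylate
Conditions: Boc2O (2.5 equiv), DMAP (0.1 equiv), MeCN, rt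
Reagents that add atoms: di-tert-butyl dicarbonate, CC(C)(C)OC(=O)OC(=O)OC(C)(C)C
Why: DMAP-catalysed N-tert-butoxycarbonylation of both acidic urea N–H groups, which removes every N–H, tames the electron-rich thiophene and later activates the urea carbonyl for cleavage.

Step 3
Reactants: 3 di-tert-butyl 2-oxo-thieno[3,4-d]imidazole-1,3-dicarboxylate
Product: 4 di-tert-butyl 4-bromo-2-oxo-thieno[3,4-d]imidazole-1,3-dicarboxylate
Conditions: NBS (1.0 equiv), DMF, 0 °C → rt, dark
Reagents that add atoms: N-bromosuccinimide, O=C1CCC(=O)N1Br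
Why: Electrophilic aromatic bromination at a thiophene α-position, where both open sites are equivalent and the first bromine deactivates the ring, so one equivalent of NBS under acid-free conditions should stop at the monobromide and spare Boc.

Step 4
Reactants: 4 di-tert-butyl 4-bromo-2-oxo-thieno[3,4-d]imidazole-1,3-dicarboxylate; 5 4-methoxyphenylboronic acid
Product: 6 di-tert-butyl 4-(4-methoxyphenyl)-2-oxo-thieno[3,4-d]imidazole-1,3-dicarboxylate
Conditions: Pd(OAc)2 (2 mol %), SPhos (4 mol %), K3PO4 (2 equiv), toluene with a trace of water, 60 °C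
Reagents that add atoms: none
Why: Suzuki–Miyaura coupling, in which zerovalent palladium inserts into the reactive 2-thienyl C–Br bond, the bulky electron-rich phosphine copes with the neighbouring N-Boc group, and a weakly nucleophilic phosphate in toluene at moderate temperature spares the activated urea.

Step 5
Reactants: 6 di-tert-butyl 4-(4-methoxyphenyl)-2-oxo-thieno[3,4-d]imidazole-1,3-dicarboxylate
Product: 8 di-tert-butyl 4-(4-methoxyphenyl)-2-oxo-thieno[3,4-d]imidazole-1,3-dicarboxylate 5,5-dioxide, via thiophene S-oxide 7 (not isolated)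
Conditions: mCPBA (3 equiv), ClCH2CH2Cl, rt → 50 °C; aq. Na2S2O3/NaHCO3 wash; stored cold, used promptly
Reagents that add atoms: 3-chloroperbenzoic acid, OOC(=O)c1cccc(Cl)c1
Why: Stepwise peracid S-oxidation of a thiophene, a reaction that works even on halogen-deactivated thiophenes, in which non-aromatic 7 is oxidised faster than 6 and three ring substituents should slow the self-dimerisation typical of unhindered thiophene dioxides.

Step 6
Reactants: 9 3,4-bis(benzyloxy)benzaldehyde
Product: 11 3,4-bis(benzyloxy)phenol, via aryl formate 10 (not isolated)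
Conditions: mCPBA (1.3 equiv), CH2Cl2, rt; aq. NaHCO3 wash, concentrate; then K2CO3 (0.2 equiv), MeOH, rt
Reagents that add atoms: 3-chloroperbenzoic acid, OOC(=O)c1cccc(Cl)c1
Why: Baeyer–Villiger oxidation with aryl migration (Dakin-type outcome), favoured by the para-benzyloxy donor, followed by base-catalysed methanolysis of the formate.

Step 7
Reactants: 11 3,4-bis(benzyloxy)phenol
Product: 12 2-bromo-4,5-bis(benzyloxy)phenol
Conditions: NBS (1.0 equiv), MeCN, −20 → 0 °C
Reagents that add atoms: N-bromosuccinimide, O=C1CCC(=O)N1Br
Why: Electrophilic aromatic bromination at the only position that is ortho to the hydroxyl, para to a benzyloxy group and not wedged between two substituents.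

Step 8
Reactants: 12 2-bromo-4,5-bis(benzyloxy)phenol
Product: 15 4,5-bis(benzyloxy)-2-(trimethylsilyl)phenyl trifluoromethanesulfonate, via silyl ether 13 (not isolated), via lithium phenoxide 14 (not isolated)
Conditions: HMDS (1 equiv), THF, 65 °C, then evaporate; n-BuLi (1.1 equiv), THF, −78 °C; Tf2O (1.2 equiv), −78 → 0 °C
Reagents that add atoms: hexamethyldisilazane, C[Si](C)(C)N[Si](C)(C)C; trifluoromethanesulfonic anhydride, O=S(=O)(OS(=O)(=O)C(F)(F)F)C(F)(F)F
Why: O-silylation, bromine–lithium exchange (much faster at −78 °C than benzylic deprotonation), O-to-C silyl shift (retro-Brook rearrangement) and O-triflation of the resulting phenoxide, the standard sequence to ortho-silylaryl triflates.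

Step 9
Reactants: 8 di-tert-butyl 4-(4-methoxyphenyl)-2-oxo-thieno[3,4-d]imidazole-1,3-dicarboxylate 5,5-dioxide; 15 4,5-bis(benzyloxy)-2-(trimethylsilyl)phenyl trifluoromethanesulfonate
Product: 18 di-tert-butyl 6,7-bis(benzyloxy)-4-(4-methoxyphenyl)-2-oxo-naphtho[2,3-d]imidazole-1,3-dicarboxylate, via aryne 16 (not isolated), via sulfonyl-bridged cycloadduct 17 (not isolated)
Conditions: CsF (4 equiv, dried), dry MeCN/toluene, rt → 40 °C, 15 (1.5–2 equiv) added slowly to 8
Reagents that add atoms: none
Why: Fluoride attacks silicon in 15 and triflate departs, so aryne 16 is released slowly under almost neutral conditions and stays dilute beside the diene. The bent, strongly electrophilic triple bond of 16 adds suprafacially across the termini C4 and C6 of the ring-locked s-cis diene of 8, which lost its thiophene aromaticity on oxidation; this concerted intermolecular [4+2] annulation closes six-membered ring B by making C1–C8a and C4–C4a together. Bridged sulfone 17 then expels SO2 in a cheletropic step driven by aromatisation, which makes the sequence irreversible and gives the naphthalene without a separate oxidation. The closest known reaction type is the aryne Diels–Alder reaction of substituted thiophene S,S-dioxides with SO2 extrusion to naphthalenes, applied here to a member of that class that carries two acylated nitrogens. The two bridgehead centres of 17 are tied to each other by the bridge, arise as a racemate and vanish with SO2, so no stereocentre has to be controlled. The step needs carbon rather than nitrogen capture and no regiochemical choice: 8 has no N–H, each nitrogen lone pair is shared by Boc, urea carbonyl and vinyl sulfone and is too poor a nucleophile for N-arylation or for aryne insertion into an N–C(O) bond, and the mirror plane of 16 makes both orientations identical.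

Step 10
Reactants: 18 di-tert-butyl 6,7-bis(benzyloxy)-4-(4-methoxyphenyl)-2-oxo-naphtho[2,3-d]imidazole-1,3-dicarboxylate
Product: 19 di-tert-butyl [6,7-bis(benzyloxy)-1-(4-methoxyphenyl)naphthalene-2,3-diyl]dicarbamate
Conditions: LiOH (4 equiv), THF/H2O, 0 °C → rt
Reagents that add atoms: none
Why: Hydrolysis of a Boc-activated urea on the principle used to open N-Boc lactams and N-Boc oxazolidinones, in which hydroxide attacks the ring carbonyl (the most electrophilic and least shielded of the three because both flanking nitrogens are acylated twice), an N-aryl carbamate anion leaves and the carbamic acid loses CO2.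

Step 11
Reactants: 19 di-tert-butyl [6,7-bis(benzyloxy)-1-(4-methoxyphenyl)naphthalene-2,3-diyl]dicarbamate
Product: 21 N,N'-[6,7-bis(benzyloxy)-1-(4-methoxyphenyl)naphthalene-2,3-diyl]diformamide, via diamine dihydrochloride 20 (not isolated)
Conditions: HCl (4 M in dioxane), CH2Cl2, 0 °C → rt, evaporate; then AcOCHO (6 equiv, preformed from HCO2H and Ac2O), Et3N (2.2 equiv), THF, −20 → 0 °C, Ar
Reagents that add atoms: acetic formic anhydride, CC(=O)OC=O
Why: Acidolysis of the Boc groups followed by N-formylation with a mixed anhydride, in which the air-sensitive diamine is kept as its salt and then meets excess reagent in the cold so that the second formylation outruns acid- or heat-promoted cyclodehydration to the naphthoimidazole.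

Step 12
Reactants: 21 N,N'-[6,7-bis(benzyloxy)-1-(4-methoxyphenyl)naphthalene-2,3-diyl]diformamide
Product: 22 melanocin E
Conditions: H2 (1 atm), 10% Pd/C, degassed THF/MeOH, rt; filtration under Ar
Reagents that add atoms: none
Why: Catalytic hydrogenolysis of the two benzyl aryl ethers, which leaves the formamides, the aryl methyl ether and the naphthalene untouched and needs only an oxygen-free filtration to protect the catechol.

Compound list
1 | 3,4-diaminothiophene dihydrochloride | Nc1cscc1N.Cl.Cl | starting material
2 | 1,3-dihydro-2H-thieno[3,4-d]imidazol-2-one | O=C1Nc2cscc2N1 | intermediate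
3 | di-tert-butyl 2-oxo-thieno[3,4-d]imidazole-1,3-dicarboxylate | CC(C)(C)OC(=O)N1C(=O)N(C(=O)OC(C)(C)C)c2cscc21 | intermediate
4 | di-tert-butyl 4-bromo-2-oxo-thieno[3,4-d]imidazole-1,3-dicarboxylate | CC(C)(C)OC(=O)N1C(=O)N(C(=O)OC(C)(C)C)c2c(Br)scc21 | intermediate
5 | 4-methoxyphenylboronic acid | COc1ccc(cc1)B(O)O | starting material
6 | di-tert-butyl 4-(4-methoxyphenyl)-2-oxo-thieno[3,4-d]imidazole-1,3-dicarboxylate | COc1ccc(cc1)-c1scc2N(C(=O)OC(C)(C)C)C(=O)N(C(=O)OC(C)(C)C)c12 | intermediate
7 | di-tert-butyl 4-(4-methoxyphenyl)-2-oxo-thieno[3,4-d]imidazole-1,3-dicarboxylate 5-oxide (sulfur inverts readily, no configuration assigned; not isolated) | COc1ccc(cc1)C1=C2N(C(=O)OC(C)(C)C)C(=O)N(C(=O)OC(C)(C)C)C2=CS1=O | intermediate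
8 | di-tert-butyl 4-(4-methoxyphenyl)-2-oxo-thieno[3,4-d]imidazole-1,3-dicarboxylate 5,5-dioxide | COc1ccc(cc1)C1=C2N(C(=O)OC(C)(C)C)C(=O)N(C(=O)OC(C)(C)C)C2=CS1(=O)=O | intermediate
9 | 3,4-bis(benzyloxy)benzaldehyde | O=Cc1ccc(OCc2ccccc2)c(OCc2ccccc2)c1 | starting material
10 | 3,4-bis(benzyloxy)phenyl formate (not isolated) | O=COc1ccc(OCc2ccccc2)c(OCc2ccccc2)c1 | intermediate
11 | 3,4-bis(benzyloxy)phenol | Oc1ccc(OCc2ccccc2)c(OCc2ccccc2)c1 | intermediate
12 | 2-bromo-4,5-bis(benzyloxy)phenol | Oc1cc(OCc2ccccc2)c(OCc2ccccc2)cc1Br | intermediate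
13 | [2-bromo-4,5-bis(benzyloxy)phenoxy]trimethylsilane (not isolated) | C[Si](C)(C)Oc1cc(OCc2ccccc2)c(OCc2ccccc2)cc1Br | intermediate
14 | lithium 4,5-bis(benzyloxy)-2-(trimethylsilyl)phenoxide (not isolated) | [Li+].[O-]c1cc(OCc2ccccc2)c(OCc2ccccc2)cc1[Si](C)(C)C | intermediate
15 | 4,5-bis(benzyloxy)-2-(trimethylsilyl)phenyl trifluoromethanesulfonate | C[Si](C)(C)c1cc(OCc2ccccc2)c(OCc2ccccc2)cc1OS(=O)(=O)C(F)(F)F | intermediate
16 | 4,5-bis(benzyloxy)benzyne (not isolated) | C1#CC=C(OCc2ccccc2)C(OCc2ccccc2)=C1 | intermediate
17 | sulfonyl-bridged cycloadduct, di-tert-butyl 6,7-bis(benzyloxy)-4-(4-methoxyphenyl)-2-oxo-4,9-dihydro-4,9-epithionaphtho[2,3-d]imidazole-1,3-dicarboxylate S,S-dioxide (racemic, one enantiomer drawn; not isolated) | COc1ccc(cc1)[C@]12c3cc(OCc4ccccc4)c(OCc4ccccc4)cc3[C@H](S1(=O)=O)C5=C2N(C(=O)OC(C)(C)C)C(=O)N5C(=O)OC(C)(C)C | intermediate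
18 | di-tert-butyl 6,7-bis(benzyloxy)-4-(4-methoxyphenyl)-2-oxo-naphtho[2,3-d]imidazole-1,3-dicarboxylate | COc1ccc(cc1)-c1c2N(C(=O)OC(C)(C)C)C(=O)N(C(=O)OC(C)(C)C)c2cc2cc(OCc3ccccc3)c(OCc3ccccc3)cc12 | intermediate
19 | di-tert-butyl [6,7-bis(benzyloxy)-1-(4-methoxyphenyl)naphthalene-2,3-diyl]dicarbamate | COc1ccc(cc1)-c1c(NC(=O)OC(C)(C)C)c(NC(=O)OC(C)(C)C)cc2cc(OCc3ccccc3)c(OCc3ccccc3)cc12 | intermediate
20 | 6,7-bis(benzyloxy)-1-(4-methoxyphenyl)naphthalene-2,3-diamine dihydrochloride (not isolated) | COc1ccc(cc1)-c1c(N)c(N)cc2cc(OCc3ccccc3)c(OCc3ccccc3)cc12.Cl.Cl | intermediate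
21 | N,N'-[6,7-bis(benzyloxy)-1-(4-methoxyphenyl)naphthalene-2,3-diyl]diformamide | COc1ccc(cc1)-c1c(NC=O)c(NC=O)cc2cc(OCc3ccccc3)c(OCc3ccccc3)cc12 | intermediate
22 | melanocin E, N,N'-[6,7-dihydroxy-1-(4-methoxyphenyl)naphthalene-2,3-diyl]diformamide | COc1ccc(-c2c(NC=O)c(NC=O)cc3cc(O)c(O)cc23)cc1 | target

Total step count: 12. Longest linear sequence: 9 steps (steps 1–5 and 9–12); the aryne arm (steps 6–8) is convergent.

Steps most likely to fail

Step 9. Fluoride or traces of hydroxide may strip a Boc group or open the activated urea, and the N–H so exposed would be arylated by the aryne. The sulfone may also dimerise faster than it meets the dilute aryne. Fallback: a fluoride-free, thermally triggered aryne.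
- It sets out from aldehyde 9. Nitration (HNO3, AcOH, 0–10 °C) para to the 3-benzyloxy group should give 4,5-bis(benzyloxy)-2-nitrobenzaldehyde F1.
- Pinnick oxidation (NaClO2, NaH2PO4, 2-methyl-2-butene) should give 4,5-bis(benzyloxy)-2-nitrobenzoic acid F2.
- Fe powder with NH4Cl in aqueous ethanol, which spares benzyl ethers, should give 2-amino-4,5-bis(benzyloxy)benzoic acid F3.
- Slow addition of F3 to isoamyl nitrite and sulfone 8 in refluxing 1,2-dichloroethane generates 4,5-bis(benzyloxy)-2-diazoniobenzoate F4. It never accumulates and loses N2 and CO2 to the same aryne 16.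
- Cycloaddition through 17 brings the route back at 18.

Step 5. Long contact with excess peracid may erode the product by epoxidation of the electron-poor diene or attack on the anisyl ring. The sulfone may also dimerise with SO2 loss during isolation. Fallback: stop at the sulfoxide level and use that compound as the diene.
- It sets out from 6. One equivalent of mCPBA with BF3·OEt2 in CH2Cl2 at −20 °C should give S-oxide 7, whose coordination to boron blocks the second oxygen transfer. The short, cold contact is expected to spare Boc on these weakly basic nitrogens.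
- After a cold NaHCO3 quench, crude 7 is combined at once with 15 and CsF as in step 9.
- Thiophene S-oxides are more reactive dienes than the dioxides. The sulfinyl-bridged cycloadduct F5, with oxygen expected on the side of the benzo ring, extrudes SO on formation or gentle warming.
- The route is rejoined at 18, bypassing 8.

Step 10. Hydroxide may attack an exocyclic Boc carbonyl instead of the ring carbonyl. This loss of the protecting group would end in the free cyclic urea, which resists hydrolysis. Fallback: reductive instead of hydrolytic cleavage, on the model of borohydride cleavage of Boc-activated amides.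
- It sets out from 18, using NaBH4 (excess) in THF/EtOH at 0 °C → rt. Hydride adds only to the ring carbonyl, because carbamate carbonyls are inert to borohydride.
- The ring opens to the ring-opened N-formyl carbamate F6.
- Further hydride delivery to its very electrophilic formyl group releases the former urea carbon as methanol, and the route is rejoined at 19.

Further compounds
F1 | step 9 | 4,5-bis(benzyloxy)-2-nitrobenzaldehyde | O=Cc1cc(OCc2ccccc2)c(OCc2ccccc2)cc1[N+](=O)[O-]
F2 | step 9 | 4,5-bis(benzyloxy)-2-nitrobenzoic acid | OC(=O)c1cc(OCc2ccccc2)c(OCc2ccccc2)cc1[N+](=O)[O-]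
F3 | step 9 | 2-amino-4,5-bis(benzyloxy)benzoic acid | Nc1cc(OCc2ccccc2)c(OCc2ccccc2)cc1C(O)=O
F4 | step 9 | 4,5-bis(benzyloxy)-2-diazoniobenzoate | [O-]C(=O)c1cc(OCc2ccccc2)c(OCc2ccccc2)cc1[N+]#N
F5 | step 5 | sulfinyl-bridged cycloadduct, di-tert-butyl 6,7-bis(benzyloxy)-4-(4-methoxyphenyl)-2-oxo-4,9-dihydro-4,9-epithionaphtho[2,3-d]imidazole-1,3-dicarboxylate S-oxide (racemic, one enantiomer drawn) | COc1ccc(cc1)[C@]12c3cc(OCc4ccccc4)c(OCc4ccccc4)cc3[C@H]([S@@]1=O)C5=C2N(C(=O)OC(C)(C)C)C(=O)N5C(=O)OC(C)(C)C
F6 | step 10 | ring-opened N-formyl carbamate, tert-butyl [6,7-bis(benzyloxy)-3-(tert-butoxycarbonylamino)-4-(4-methoxyphenyl)naphthalen-2-yl](formyl)carbamate | COc1ccc(cc1)-c1c(NC(=O)OC(C)(C)C)c(N(C=O)C(=O)OC(C)(C)C)cc2cc(OCc3ccccc3)c(OCc3ccccc3)cc12
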